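**Retrosynthetic overview**
1. Lychnopholide ⇒ C8–O acylation with angelic acid ⇒ the 8‑hydroxy furanoheliangolide core.
2. Core ⇒ C6–C7 and O6–C12 disconnection: a visible‑light, Cr‑catalysed intramolecular 2‑(methoxycarbonyl)allylation/lactonisation of a seco (Z)‑enal/allylic bromide. This one step closes the 10‑membered carbocycle and the α‑methylene‑γ‑lactone, and sets C6 and C7 from C8.
3. Allylic bromide ⇒ C7=C11 by Morita–Baylis–Hillman reaction with methyl acrylate, then SN2′ bromide, from a C7 aldehyde carried on a preformed 3(2H)‑furanone.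
4. Furanone ⇒ O10–C3 by 5‑endo‑dig closure and C1–C2 by acetylide addition to a lactone. The partners are a (Z)‑enynal acetal (Z‑C4=C5 bought) and an α‑hydroxy‑α‑methyl‑γ‑lactone.
5. Lactone ⇒ (S)‑5‑(hydroxymethyl)butyrolactone. C8 is bought; C10 is set by anti‑selective enolate methylation then oxygenation. Ring order: furanone first, then carbocycle and lactone together.

Assumption: 1, 5, 11 and 16 are treated as catalogue chemicals. Germacrane numbering (C1–C15) of the target is used in the comments.

**Step 1**
Reactants: 1, (S)‑5‑(hydroxymethyl)dihydrofuran‑2(3H)‑one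
Product: 2, (S)‑5‑[(triethylsilyloxy)methyl]dihydrofuran‑2(3H)‑one
Conditions: TESCl, imidazole, CH2Cl2, 0 °C → rt
Reagents that add atoms: chlorotriethylsilane, CC[Si](Cl)(CC)CC
Why: Standard silylation that leaves the bought C8 centre untouched; TES is chosen because a primary TES ether can later be oxidised directly to the aldehyde.

**Step 2**
Reactants: 2
Product: 3, (3R,5S)‑3‑methyl‑5‑[(triethylsilyloxy)methyl]dihydrofuran‑2(3H)‑one (trans major, minor 3S epimer carried on)
Conditions: LDA (1.05 equiv), THF, −78 °C; MeI, −78 → −40 °C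
Reagents that add atoms: iodomethane, CI
Why: Kinetic lactone enolate alkylation, with MeI entering anti to the C5 side chain; this centre is planarised again in Step 3, so the ratio does not matter.

**Step 3**
Reactants: 3
Product: 4, (3R,5S)‑3‑hydroxy‑3‑methyl‑5‑[(triethylsilyloxy)methyl]dihydrofuran‑2(3H)‑one (OH trans, CH3 cis to CH2OTES)
Conditions: LDA (1.2 equiv), THF, −78 °C; P(OEt)3, O2, −78 °C; AcOH quench
Reagents that add atoms: dioxygen, O=O
Why: Enolate oxygenation with in situ phosphite reduction of the hydroperoxide; O2 attacks the planar trisubstituted enolate anti to CH2OTES, so C8 (S) sets C10 (R).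

**Step 4**
Reactants: 5, (Z)‑3‑methylpent‑2‑en‑4‑yn‑1‑ol
Product: 6, (Z)‑3‑methylpent‑2‑en‑4‑ynal
Conditions: activated MnO2, CH2Cl2, rt, dark
Reagents that add atoms: none
Why: Neutral heterogeneous allylic oxidation keeps the bought Z geometry (future C4=C5).

**Step 5**
Reactants: 6
Product: 7, (Z)‑5,5‑dimethoxy‑3‑methylpent‑3‑en‑1‑yne
Conditions: MeOTMS (2.5 equiv), TMSOTf (2 mol %), CH2Cl2, −78 °C; pyridine quench
Reagents that add atoms: methoxytrimethylsilane, CO[Si](C)(C)C
Why: Noyori aprotic acetalisation at −78 °C masks C6 at the aldehyde oxidation level without acid‑catalysed Z→E isomerisation.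

**Step 6**
Reactants: 4; 7 (2.3 equiv, excess recovered)
Product: 8, (2Z,7R,9S)‑7,9‑dihydroxy‑1,1‑dimethoxy‑3,7‑dimethyl‑10‑(triethylsilyloxy)dec‑2‑en‑4‑yn‑6‑one (in equilibrium with its five‑membered lactol)
Conditions: 7, n‑BuLi (2.2 equiv), THF, −78 °C; add 4, −78 → −40 °C; AcOH/THF quench at −78 °C
Reagents that add atoms: none (both partners are numbered reactants)
Why: 1,2‑addition of a lithium acetylide to a γ‑lactone forms C1–C2; the lactolate is stable at low temperature and blocks over‑addition, the first equivalent only deprotonates the tertiary OH, and no stereocentre is touched.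

**Step 7**
Reactants: 8
Product: 9, (R)‑2‑[(S)‑2,3‑bis(triethylsilyloxy)propyl]‑5‑[(Z)‑4,4‑dimethoxybut‑2‑en‑2‑yl]‑2‑methylfuran‑3(2H)‑one
Conditions: (Ph3P)AuNTf2 (3 mol %), CH2Cl2, rt; then imidazole, TESCl, 0 °C → rt (one pot)
Reagents that add atoms: chlorotriethylsilane, CC[Si](Cl)(CC)CC
Why: π‑acid‑catalysed 5‑endo‑dig oxa‑Michael closure (Baldwin‑allowed) of the C10 hydroxyl onto the ynone gives the 3(2H)‑furanone under neutral conditions with C10 unchanged; the freed C8 carbinol is silylated in the same flask.

**Step 8**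
Reactants: 9
Product: 10, (S)‑3‑{(R)‑5‑[(Z)‑4,4‑dimethoxybut‑2‑en‑2‑yl]‑2‑methyl‑3‑oxo‑2,3‑dihydrofuran‑2‑yl}‑2‑(triethylsilyloxy)propanal
Conditions: (COCl)2 (3 equiv), DMSO (6 equiv), CH2Cl2, −78 → −40 °C; i‑Pr2NEt, −78 → 0 °C
Reagents that add atoms: none
Why: Under Swern conditions a primary TES ether is converted directly into the aldehyde while the secondary TES ether survives, which saves a deprotection; the anhydrous medium leaves the acetal intact.

**Step 9**
Reactants: 10; 11, methyl acrylate
Product: 12, methyl (4S)‑5‑{(R)‑5‑[(Z)‑4,4‑dimethoxybut‑2‑en‑2‑yl]‑2‑methyl‑3‑oxo‑2,3‑dihydrofuran‑2‑yl}‑3‑hydroxy‑2‑methylene‑4‑(triethylsilyloxy)pentanoate (C7 carbinol epimers)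
Conditions: 11 (5 equiv), quinuclidine (0.5 equiv), MeOH (2 equiv), rt
Reagents that add atoms: methyl acrylate (11), C=CC(=O)OC
Why: Morita–Baylis–Hillman reaction on an activated α‑silyloxy aldehyde installs C11–C13; the new carbinol centre is destroyed in Step 10.

**Step 10**
Reactants: 12
Product: 13, methyl (S,Z)‑2‑(bromomethyl)‑5‑{(R)‑5‑[(Z)‑4,4‑dimethoxybut‑2‑en‑2‑yl]‑2‑methyl‑3‑oxo‑2,3‑dihydrofuran‑2‑yl}‑4‑(triethylsilyloxy)pent‑2‑enoate
Conditions: MsCl, Et3N, CH2Cl2, −20 °C; then LiBr, THF, 0 °C → rt
Reagents that add atoms: lithium bromide, [Li+].[Br-]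
Why: Mesylation followed by SN2′ bromide displacement of the Baylis–Hillman alcohol gives the thermodynamic (Z)‑2‑(bromomethyl)enoate, with no Br+ or HBr that could attack the furanone or the acetal.

**Step 11**
Reactants: 13
Product: 14, methyl (S,Z)‑2‑(bromomethyl)‑5‑{(R)‑2‑methyl‑3‑oxo‑5‑[(Z)‑4‑oxobut‑2‑en‑2‑yl]‑2,3‑dihydrofuran‑2‑yl}‑4‑(triethylsilyloxy)pent‑2‑enoate
Conditions: SiO2/10 % aq. oxalic acid, CH2Cl2, 0 °C → rt, dark; used at once
Reagents that add atoms: water, O
Why: The allylic dimethyl acetal hydrolyses through a stabilised oxocarbenium ion much faster than a secondary TES ether cleaves, which releases the (Z)‑enal under very mild acid.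

**Step 12 (key step)**
Reactants: 14
Product: 15, 8‑O‑deangeloyl‑lychnopholide, the (6R,7R,8S,10R,4Z)‑8‑hydroxy furanoheliangolide core
Conditions: CrCl3·3THF (20 mol %), eosin Y (TBA salt, 3 mol %), Hantzsch ester (1.5 equiv), 2,4,6‑collidine (2 equiv), THF/DMF 4:1, syringe‑pump addition of 14 to 2 mM, 530 nm LEDs, 20 °C; work‑up 1 M HCl/THF, 0 °C → rt
Reagents that add atoms: none
Why: Proposed new method: a light‑driven, chromium‑catalytic, macrocyclising Nozaki–Hiyama/Barbier 2‑(alkoxycarbonyl)allylation. Excited eosin Y is reductively quenched by the Hantzsch ester, and the dye radical anion (about −1.1 V) together with the Hantzsch radical reduces Cr(III) to Cr(II); two Cr(II) convert the allylic bromide, via the 2‑carbomethoxyallyl radical, into a σ‑allyl–Cr(III) species that equilibrates to the (E)‑crotyl‑type geometry, binds the (Z)‑enal and attacks through C7 in a closed chair transition state (anti addition, hence trans C6/C7); the C7 face is chosen by C8 (C8–H in the alkene plane to avoid A1,3 strain, non‑chelating OTES anti, C9 tether gauche), which gives 6R,7R; collidinium protonates the Cr alkoxide to turn the metal over, and the acidic work‑up completes lactonisation and removes TES; a silyl ether is kept on C8 instead of the ester because it should resist reductive 1,4‑elimination and cannot enforce the chelated syn (cis‑lactone) pathway; the low‑triplet‑energy dye and green light limit Z/E scrambling of the dienal; the closest known reaction types are stoichiometric CrCl2 macrocyclisation of ω‑formyl 2‑(bromomethyl)enoates and intermolecular dual photoredox/chromium carbonyl allylation, neither of which has been shown as a catalytic medium‑ring closure.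

**Step 13**
Reactants: 15; 16, angelic acid [(Z)‑2‑methylbut‑2‑enoic acid]
Product: 17, lychnopholide
Conditions: 16, 2,4,6‑Cl3C6H2COCl, Et3N, toluene, rt; then 15, 75 °C (no DMAP)
Reagents that add atoms: angelic acid (16), C/C=C(/C)C(=O)O
Why: Yamaguchi mixed‑anhydride esterification without a nucleophilic catalyst acylates the C8 hydroxyl with retention at C8 and without angelate→tiglate isomerisation.

**Compound list**
1 | (S)‑5‑(hydroxymethyl)dihydrofuran‑2(3H)‑one | OC[C@@H]1CCC(=O)O1 | starting material
2 | (S)‑5‑[(triethylsilyloxy)methyl]dihydrofuran‑2(3H)‑one | CC[Si](CC)(CC)OC[C@@H]1CCC(=O)O1 | intermediate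
3 | (3R,5S)‑3‑methyl lactone (major) | CC[Si](CC)(CC)OC[C@@H]1C[C@@H](C)C(=O)O1 | intermediate
4 | (3R,5S)‑3‑hydroxy‑3‑methyl lactone | CC[Si](CC)(CC)OC[C@@H]1C[C@@](C)(O)C(=O)O1 | intermediate
5 | (Z)‑3‑methylpent‑2‑en‑4‑yn‑1‑ol | C#C/C(C)=C\CO | starting material
6 | (Z)‑3‑methylpent‑2‑en‑4‑ynal | C#C/C(C)=C\C=O | intermediate
7 | (Z)‑5,5‑dimethoxy‑3‑methylpent‑3‑en‑1‑yne | C#C/C(C)=C\C(OC)OC | intermediate
8 | α′‑hydroxy ynone (2Z,7R,9S) | COC(OC)/C=C(/C)C#CC(=O)[C@](C)(O)C[C@H](O)CO[Si](CC)(CC)CC | intermediate
9 | bis‑TES furanone acetal | COC(OC)/C=C(/C)C1=CC(=O)[C@@](C)(C[C@H](O[Si](CC)(CC)CC)CO[Si](CC)(CC)CC)O1 | intermediate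
10 | C7 aldehyde | COC(OC)/C=C(/C)C1=CC(=O)[C@@](C)(C[C@H](O[Si](CC)(CC)CC)C=O)O1 | intermediate
11 | methyl acrylate | C=CC(=O)OC | starting material
12 | Baylis–Hillman adduct (C7 epimers) | COC(OC)/C=C(/C)C1=CC(=O)[C@@](C)(C[C@H](O[Si](CC)(CC)CC)C(O)C(=C)C(=O)OC)O1 | intermediate
13 | (Z)‑allylic bromide acetal | COC(OC)/C=C(/C)C1=CC(=O)[C@@](C)(C[C@H](O[Si](CC)(CC)CC)/C=C(\CBr)C(=O)OC)O1 | intermediate
14 | seco (Z)‑enal/allylic bromide | O=C/C=C(/C)C1=CC(=O)[C@@](C)(C[C@H](O[Si](CC)(CC)CC)/C=C(\CBr)C(=O)OC)O1 | intermediate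
15 | 8‑O‑deangeloyl‑lychnopholide | C=C1C(=O)O[C@@H]2/C=C(/C)C3=CC(=O)[C@@](C)(C[C@H](O)[C@@H]12)O3 | intermediate
16 | angelic acid | C/C=C(/C)C(=O)O | starting material
17 | lychnopholide | C=C1C(=O)O[C@@H]2/C=C(/C)C3=CC(=O)[C@@](C)(C[C@H](OC(=O)/C(C)=C\C)[C@@H]12)O3 | target

**Totals**
- Total steps: 13.
- Longest linear sequence: 11 (Steps 1–3 and 6–13). Steps 4–5 form a two‑step side branch.

**Steps most likely to fail**
1. **Step 12 (new reaction).**
   - Risks: slow medium‑ring closure, protodebromination or oligomerisation, enal pinacol coupling, and photoisomerisation.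
   - Fallback (known chemistry, different ring order): omit the Au cyclisation and carry the acyclic ynone, with C8 and C10 as TES ethers, through Steps 8–11. Close the less strained 10‑membered enynone with classical stoichiometric CrCl2 (dark Nozaki–Hiyama‑type allylation, high dilution). Then desilylate and build the furanone transannularly by Au(I) 5‑endo‑dig cyclisation.
2. **Step 11.**
   - Risks: Z→E isomerisation of the dienal, or premature loss of the C8 TES group.
   - Fallback: change the C6 oxidation‑state strategy. Use the PMB ether of 5 as the acetylide partner, release the alcohol with DDQ after Step 10, and oxidise the (Z)‑allylic alcohol with MnO2 just before cyclisation. Both operations are neutral. This adds one step to the linear sequence and removes one from the branch.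
3. **Step 13.**
   - Risks: a hindered C8 hydroxyl, isomerisation to the tiglate, translactonisation to the 8,12‑olide, or amine addition to the methylene lactone at 75 °C.
   - Fallback: build the angelate C=C on the ester. Acylate 15 at rt with 2‑(diphenoxyphosphoryl)propanoic acid (EDC), then run a Z‑selective Ando‑type Horner–Wadsworth–Emmons olefination with acetaldehyde (NaI/DBU).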